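**Retrosynthetic overview**
- The target comes from global desilylation of a protected chalcone, whose C8–acyl bond is made from an 8-bromochroman (Br–Li exchange) and a cinnamoyl Weinreb amide (Heck product of silylated 4-iodophenol and N-methoxy-N-methylacrylamide).
- Ring C (the dihydropyran) is the only ring built: O1–C2 is closed by an invertive Mitsunobu etherification of a (1S)-benzylic alcohol set by Ru-catalysed transfer hydrogenation; all four benzene rings come in as phenols.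
- Key bond C4–C4a: Rh-catalysed enantioselective 1,4-arylation of a (5R)-1,7-diarylhept-2-en-1-one with the arylzinc of ring A (sets C4).
- The enone comes from Ru cross-metathesis of a homoallylic silyl ether (Heck of silylated 4-iodophenol with allyl alcohol, then Brown allylation, which sets the carbinol) with an aryl vinyl ketone (4-bromophenol, acrolein).
- Ring A comes from resorcinol by Ir-catalysed C–H borylation/oxidation and O-methylation; its two MOM ethers direct the metalation.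

Assumption: the SMILES is read as the (2R,4S)-chroman (2,4-trans) with a (2R)-carbinol in the side chain; in the O-silylated intermediates the same geometry at C4 carries the descriptor R because the CIP priorities change.

Abbreviations in names: MOM = methoxymethyl, TBS = tert-butyldimethylsilyl, TIPS = triisopropylsilyl, TMS = trimethylsilyl, TES = triethylsilyl, Ipc = isopinocampheyl, TBSO/TIPSO/TMSO = the corresponding silyloxy groups.

**Step 1**
Reactants: 1 resorcinol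
Product: 2 1,3-bis(methoxymethoxy)benzene
Conditions: MOMCl (2.4 equiv), i-Pr2NEt, CH2Cl2, 0 °C → rt
Reagents that add atoms: chloromethyl methyl ether, COCCl
Why: Double O-alkylation of the phenols (Williamson-type acetal formation) installs the MOM groups that later direct the ortho-lithiation.

**Step 2**
Reactants: 2 1,3-bis(methoxymethoxy)benzene
Product: 4 3,5-bis(methoxymethoxy)phenol, via aryl pinacol boronate 3 (not isolated)
Conditions: [Ir(OMe)(cod)]2 (1.5 mol%), 4,4'-di-tert-butyl-2,2'-bipyridine (3 mol%), B2pin2 (0.55 equiv), THF, 80 °C; then 30% H2O2, aq. NaOH, 0 °C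
Reagents that add atoms: hydrogen peroxide, OO
Why: Sterically controlled Ir-catalysed aromatic C–H borylation takes the only C–H without an ortho substituent (C5), and the boronate is oxidised in the same pot (C–H borylation/oxidation to a 3,5-disubstituted phenol).

**Step 3**
Reactants: 4 3,5-bis(methoxymethoxy)phenol
Product: 5 1-methoxy-3,5-bis(methoxymethoxy)benzene
Conditions: MeI, K2CO3, acetone, reflux
Reagents that add atoms: iodomethane, CI
Why: Williamson etherification of the single free phenol gives the methyl ether that ends up as the 7-OMe group.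

**Step 4**
Reactants: 6 4-iodophenol
Product: 7 (4-iodophenoxy)triisopropylsilane
Conditions: TIPSCl, imidazole, DMF, rt
Reagents that add atoms: chlorotriisopropylsilane, CC(C)[Si](Cl)(C(C)C)C(C)C
Why: Imidazole-promoted O-silylation gives a robust aryl silyl ether that survives the Pd, B, Mg, Li and Rh chemistry and is removed by fluoride at the end.

**Step 5**
Reactants: 7 (4-iodophenoxy)triisopropylsilane; 8 allyl alcohol
Product: 9 3-[4-(TIPSO)phenyl]propanal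
Conditions: Pd(OAc)2 (3 mol%), Bu4NCl, NaHCO3, DMF, 45 °C
Reagents that add atoms: none
Why: Mizoroki–Heck arylation of allyl alcohol under Jeffery conditions; β-hydride elimination toward the carbinol carbon and tautomerisation give the 3-arylpropanal.

**Step 6**
Reactants: 9 3-[4-(TIPSO)phenyl]propanal; 10 allylmagnesium bromide
Product: 13 (3R)-1-[4-(TIPSO)phenyl]hex-5-en-3-ol, via B-allyldiisopinocampheylborane 11 (not isolated), via homoallyl borinate 12 (not isolated)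
Conditions: (−)-Ipc2BOMe (made from (+)-α-pinene), Et2O, −78 → 20 °C; then 9, −78 °C; then NaBO3·4H2O, THF/H2O, 20 °C
Reagents that add atoms: none
Why: Brown asymmetric allylboration through a closed chair transition state; the (+)-α-pinene-derived reagent adds allyl to the Si face of a linear aliphatic aldehyde, which here gives the R carbinol (allyl outranks the arylethyl arm).

**Step 7**
Reactants: 13 (3R)-1-[4-(TIPSO)phenyl]hex-5-en-3-ol
Product: 14 (3R)-3-(TBSO)-1-[4-(TIPSO)phenyl]hex-5-ene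
Conditions: TBSCl, imidazole, DMF, rt
Reagents that add atoms: tert-butylchlorodimethylsilane, CC(C)(C)[Si](C)(C)Cl
Why: Standard silylation protects the carbinol (no change at the stereocentre) for the organometallic steps that follow.

**Step 8**
Reactants: 15 4-bromophenol
Product: 16 (4-bromophenoxy)triisopropylsilane
Conditions: TIPSCl, imidazole, DMF, rt
Reagents that add atoms: chlorotriisopropylsilane, CC(C)[Si](Cl)(C(C)C)C(C)C
Why: O-silylation as in step 4 gives the aryl bromide needed for Grignard formation.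

**Step 9**
Reactants: 16 (4-bromophenoxy)triisopropylsilane; 17 acrolein
Product: 19 rac-1-[4-(TIPSO)phenyl]prop-2-en-1-ol, via aryl Grignard reagent 18 (not isolated)
Conditions: Mg turnings, THF, rt; then 17, −78 °C; then sat. aq. NH4Cl
Reagents that add atoms: none
Why: Grignard 1,2-addition to the enal at low temperature gives the allylic alcohol; its configuration is irrelevant because it is oxidised next.

**Step 10**
Reactants: 19 rac-1-[4-(TIPSO)phenyl]prop-2-en-1-ol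
Product: 20 1-[4-(TIPSO)phenyl]prop-2-en-1-one
Conditions: Dess–Martin periodinane, CH2Cl2, 0 °C → rt (used at once)
Reagents that add atoms: none
Why: Hypervalent-iodine oxidation of the allylic/benzylic alcohol gives the aryl vinyl ketone under neutral conditions that do not trigger its polymerisation.

**Step 11**
Reactants: 14 (3R)-3-(TBSO)-1-[4-(TIPSO)phenyl]hex-5-ene; 20 1-[4-(TIPSO)phenyl]prop-2-en-1-one
Product: 21 (2E,5R)-5-(TBSO)-1,7-bis[4-(TIPSO)phenyl]hept-2-en-1-one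
Conditions: second-generation Hoveyda–Grubbs catalyst RuCl2(H2IMes)(=CH-C6H4-2-OiPr) (5 mol%), 20 (1.5 equiv), CH2Cl2, 40 °C
Reagents that add atoms: none
Why: Olefin cross-metathesis between an unhindered terminal alkene and an electron-poor vinyl ketone is selective for the E-configured cross product.

**Step 12**
Reactants: 7 (4-iodophenoxy)triisopropylsilane; 22 N-methoxy-N-methylprop-2-enamide
Product: 23 (2E)-N-methoxy-N-methyl-3-[4-(TIPSO)phenyl]prop-2-enamide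
Conditions: Pd(OAc)2 (2 mol%), P(o-tol)3 (4 mol%), Et3N, MeCN, 80 °C
Reagents that add atoms: none
Why: Mizoroki–Heck coupling with syn insertion and syn β-hydride elimination gives the E-cinnamoyl Weinreb amide.

**Step 13**
Reactants: 5 1-methoxy-3,5-bis(methoxymethoxy)benzene; 21 (2E,5R)-5-(TBSO)-1,7-bis[4-(TIPSO)phenyl]hept-2-en-1-one
Product: 27 (3S,5R)-3-[4-methoxy-2,6-bis(methoxymethoxy)phenyl]-5-(TBSO)-1,7-bis[4-(TIPSO)phenyl]heptan-1-one, via aryllithium 24 (not isolated), via arylzinc chloride 25 (not isolated), via trimethylsilyl enol ether 26 (not isolated)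
Conditions: 5 (1.6 equiv), n-BuLi, THF, 0 °C; ZnCl2, 0 °C → rt; then 21, [RhCl((R)-binap)]2 (2.5 mol%), Me3SiCl (2 equiv), THF, 20–40 °C; then 1 M aq. citric acid, 0 °C
Reagents that add atoms: none
Why: Proposed new method: ortho-lithiation between the two MOM ethers and Li→Zn exchange give a di-ortho-alkoxy arylzinc that transmetallates to a monovalent rhodium–BINAP complex, whose enantioface-selective carbometallation of the s-cis enone forms the C4–C4a bond and an oxa-π-allyl rhodium enolate that Me3SiCl silylates to turn the catalyst over without any proton source (so the protodemetallation that defeats 2,6-dialkoxyarylboronic acids cannot occur), setting C4 by catalyst control in the sense known for (R)-BINAP with linear E-enones; the closest known reaction is the Rh/BINAP-catalysed asymmetric 1,4-addition of arylzinc chlorides to enones with Me3SiCl (Hayashi–Miyaura-type conjugate arylation), which has not been shown for 2,6-bis(alkoxy)arylzinc reagents or for acyclic aryl enones carrying a remote silyloxy stereocentre.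

**Step 14**
Reactants: 27 (3S,5R)-3-[4-methoxy-2,6-bis(methoxymethoxy)phenyl]-5-(TBSO)-1,7-bis[4-(TIPSO)phenyl]heptan-1-one
Product: 28 (1S,3R,5R)-3-[4-methoxy-2,6-bis(methoxymethoxy)phenyl]-5-(TBSO)-1,7-bis[4-(TIPSO)phenyl]heptan-1-ol
Conditions: RuCl(p-cymene)[(S,S)-TsDPEN] (2 mol%), HCO2H/Et3N (5:2), CH2Cl2, 30 °C
Reagents that add atoms: none
Why: Noyori asymmetric transfer hydrogenation of the aryl ketone; the (S,S) catalyst gives the (S)-aryl carbinol (same sense as acetophenone to (S)-1-phenylethanol) under catalyst control, and C3 keeps its geometry (its descriptor changes only by CIP priority).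

**Step 15**
Reactants: 28 (1S,3R,5R)-3-[4-methoxy-2,6-bis(methoxymethoxy)phenyl]-5-(TBSO)-1,7-bis[4-(TIPSO)phenyl]heptan-1-ol
Product: 30 (1S,3R,5R)-3-(2,6-dihydroxy-4-methoxyphenyl)-5-(TBSO)-1,7-bis[4-(TIPSO)phenyl]heptan-1-ol, via tris(trimethylsilyl) ether 29 (not isolated)
Conditions: TMSOTf (4 equiv), 2,2'-bipyridyl (6 equiv), CH2Cl2, 0 °C; then K2CO3 (cat.), MeOH, 0 °C, 15 min
Reagents that add atoms: none
Why: Non-acidic aryl MOM cleavage: the bipyridyl-buffered silyl triflate turns ArO–MOM into ArO–TMS (bipyridyl captures the methoxymethyl cation) and silylates the benzylic OH in passing, so the acid-labile p-silyloxybenzylic alcohol never meets a Brønsted acid; brief methanolysis then frees the three OH groups while the TBS and TIPS ethers stay.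

**Step 16**
Reactants: 30 (1S,3R,5R)-3-(2,6-dihydroxy-4-methoxyphenyl)-5-(TBSO)-1,7-bis[4-(TIPSO)phenyl]heptan-1-ol
Product: 31 (2R,4R)-4-[(2R)-2-(TBSO)-4-[4-(TIPSO)phenyl]butyl]-7-methoxy-2-[4-(TIPSO)phenyl]chroman-5-ol
Conditions: PPh3, DIAD, toluene, 0 °C
Reagents that add atoms: none
Why: Intramolecular Mitsunobu etherification: either of the two equivalent phenols displaces the activated benzylic oxygen with inversion (1S becomes 2R), closing ring C as the 2,4-trans chroman and leaving the other phenol as the 5-OH.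

**Step 17**
Reactants: 31 (2R,4R)-4-[(2R)-2-(TBSO)-4-[4-(TIPSO)phenyl]butyl]-7-methoxy-2-[4-(TIPSO)phenyl]chroman-5-ol
Product: 32 (2R,4R)-5-(TBSO)-4-[(2R)-2-(TBSO)-4-[4-(TIPSO)phenyl]butyl]-7-methoxy-2-[4-(TIPSO)phenyl]chroman
Conditions: TBSCl, imidazole, DMF, 40 °C
Reagents that add atoms: tert-butylchlorodimethylsilane, CC(C)(C)[Si](C)(C)Cl
Why: Silylation of the 5-OH removes the acidic proton and places a bulky group next to C6, which steers the bromination to C8.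

**Step 18**
Reactants: 32 (2R,4R)-5-(TBSO)-4-[(2R)-2-(TBSO)-4-[4-(TIPSO)phenyl]butyl]-7-methoxy-2-[4-(TIPSO)phenyl]chroman
Product: 33 (2R,4R)-8-bromo-5-(TBSO)-4-[(2R)-2-(TBSO)-4-[4-(TIPSO)phenyl]butyl]-7-methoxy-2-[4-(TIPSO)phenyl]chroman
Conditions: NBS (1.05 equiv), CH2Cl2, −78 → −20 °C, dark
Reagents that add atoms: N-bromosuccinimide, BrN1C(=O)CCC1=O
Why: Electrophilic aromatic bromination of the trioxygenated ring goes to C8 (between OMe and the ring oxygen, para to the silyloxy group) because C6 is shielded by the 5-OTBS group, as known for 5,7-dialkoxyflavans.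

**Step 19**
Reactants: 33 (2R,4R)-8-bromo-5-(TBSO)-4-[(2R)-2-(TBSO)-4-[4-(TIPSO)phenyl]butyl]-7-methoxy-2-[4-(TIPSO)phenyl]chroman; 23 (2E)-N-methoxy-N-methyl-3-[4-(TIPSO)phenyl]prop-2-enamide
Product: 36 (2E)-1-[(2R,4R)-5-(TBSO)-4-[(2R)-2-(TBSO)-4-[4-(TIPSO)phenyl]butyl]-7-methoxy-2-[4-(TIPSO)phenyl]chroman-8-yl]-3-[4-(TIPSO)phenyl]prop-2-en-1-one, via 8-lithiochroman 34 (not isolated), via lithium hemiaminal chelate 35 (not isolated)
Conditions: n-BuLi (1.05 equiv), THF, −78 °C; then 23 (1.2 equiv), −78 → −40 °C; then AcOH (1.2 equiv), −78 °C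
Reagents that add atoms: none
Why: Bromine–lithium exchange followed by Weinreb ketone synthesis; the chelated tetrahedral adduct stops over-addition, 1,2-addition leaves the E-alkene untouched, and the acidic quench keeps the released amine from adding to the enone.

**Step 20**
Reactants: 36 (2E)-1-[(2R,4R)-5-(TBSO)-4-[(2R)-2-(TBSO)-4-[4-(TIPSO)phenyl]butyl]-7-methoxy-2-[4-(TIPSO)phenyl]chroman-8-yl]-3-[4-(TIPSO)phenyl]prop-2-en-1-one
Product: 37 (2E)-1-[(2R,4S)-5-hydroxy-4-[(2R)-2-hydroxy-4-(4-hydroxyphenyl)butyl]-2-(4-hydroxyphenyl)-7-methoxychroman-8-yl]-3-(4-hydroxyphenyl)prop-2-en-1-one (target CNP0102599.2)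
Conditions: TBAF/AcOH (1:1, 8 equiv), THF, 0 → 40 °C
Reagents that add atoms: none
Why: Buffered fluoride cleaves all five silyl ethers without touching the chalcone, the benzylic ether or any stereocentre (C4 becomes S only by CIP priority).

**Compound list**
1 | resorcinol | Oc1cccc(O)c1 | starting material
2 | 1,3-bis(methoxymethoxy)benzene | COCOc1cccc(OCOC)c1 | intermediate
3 | 2-[3,5-bis(methoxymethoxy)phenyl]-4,4,5,5-tetramethyl-1,3,2-dioxaborolane | COCOc1cc(OCOC)cc(c1)B1OC(C)(C)C(C)(C)O1 | intermediate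
4 | 3,5-bis(methoxymethoxy)phenol | COCOc1cc(O)cc(OCOC)c1 | intermediate
5 | 1-methoxy-3,5-bis(methoxymethoxy)benzene | COCOc1cc(OC)cc(OCOC)c1 | intermediate
6 | 4-iodophenol | Oc1ccc(I)cc1 | starting material
7 | (4-iodophenoxy)triisopropylsilane | Ic1ccc(O[Si](C(C)C)(C(C)C)C(C)C)cc1 | intermediate
8 | allyl alcohol (prop-2-en-1-ol) | C=CCO | starting material
9 | 3-[4-(TIPSO)phenyl]propanal | O=CCCc1ccc(O[Si](C(C)C)(C(C)C)C(C)C)cc1 | intermediate
10 | allylmagnesium bromide | C=CC[Mg]Br | starting material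
11 | B-allyldiisopinocampheylborane (Ipc groups from (+)-α-pinene) | C=CCB([C@@H]1C[C@@H]2C[C@H]([C@H]1C)C2(C)C)[C@@H]1C[C@@H]2C[C@H]([C@H]1C)C2(C)C | intermediate
12 | (3R)-1-[4-(TIPSO)phenyl]hex-5-en-3-yl diisopinocampheylborinate | C=CC[C@H](OB([C@@H]1C[C@@H]2C[C@H]([C@H]1C)C2(C)C)[C@@H]1C[C@@H]2C[C@H]([C@H]1C)C2(C)C)CCc1ccc(O[Si](C(C)C)(C(C)C)C(C)C)cc1 | intermediate
13 | (3R)-1-[4-(TIPSO)phenyl]hex-5-en-3-ol | C=CC[C@H](O)CCc1ccc(O[Si](C(C)C)(C(C)C)C(C)C)cc1 | intermediate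
14 | (3R)-3-(TBSO)-1-[4-(TIPSO)phenyl]hex-5-ene | C=CC[C@H](O[Si](C)(C)C(C)(C)C)CCc1ccc(O[Si](C(C)C)(C(C)C)C(C)C)cc1 | intermediate
15 | 4-bromophenol | Oc1ccc(Br)cc1 | starting material
16 | (4-bromophenoxy)triisopropylsilane | Brc1ccc(O[Si](C(C)C)(C(C)C)C(C)C)cc1 | intermediate
17 | acrolein (prop-2-enal) | C=CC=O | starting material
18 | [4-(TIPSO)phenyl]magnesium bromide | Br[Mg]c1ccc(O[Si](C(C)C)(C(C)C)C(C)C)cc1 | intermediate
19 | rac-1-[4-(TIPSO)phenyl]prop-2-en-1-ol | C=CC(O)c1ccc(O[Si](C(C)C)(C(C)C)C(C)C)cc1 | intermediate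
20 | 1-[4-(TIPSO)phenyl]prop-2-en-1-one | C=CC(=O)c1ccc(O[Si](C(C)C)(C(C)C)C(C)C)cc1 | intermediate
21 | (2E,5R)-5-(TBSO)-1,7-bis[4-(TIPSO)phenyl]hept-2-en-1-one | O=C(/C=C/C[C@H](O[Si](C)(C)C(C)(C)C)CCc1ccc(O[Si](C(C)C)(C(C)C)C(C)C)cc1)c1ccc(O[Si](C(C)C)(C(C)C)C(C)C)cc1 | intermediate
22 | N-methoxy-N-methylprop-2-enamide | C=CC(=O)N(C)OC | starting material
23 | (2E)-N-methoxy-N-methyl-3-[4-(TIPSO)phenyl]prop-2-enamide | CON(C)C(=O)/C=C/c1ccc(O[Si](C(C)C)(C(C)C)C(C)C)cc1 | intermediate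
24 | [4-methoxy-2,6-bis(methoxymethoxy)phenyl]lithium | [Li]c1c(OCOC)cc(OC)cc1OCOC | intermediate
25 | chloro[4-methoxy-2,6-bis(methoxymethoxy)phenyl]zinc | Cl[Zn]c1c(OCOC)cc(OC)cc1OCOC | intermediate
26 | (1Z,3S,5R)-3-[4-methoxy-2,6-bis(methoxymethoxy)phenyl]-5-(TBSO)-1-(TMSO)-1,7-bis[4-(TIPSO)phenyl]hept-1-ene | C[Si](C)(C)O/C(=C\[C@@H](c1c(OCOC)cc(OC)cc1OCOC)C[C@H](O[Si](C)(C)C(C)(C)C)CCc1ccc(O[Si](C(C)C)(C(C)C)C(C)C)cc1)c1ccc(O[Si](C(C)C)(C(C)C)C(C)C)cc1 | intermediate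
27 | (3S,5R)-3-[4-methoxy-2,6-bis(methoxymethoxy)phenyl]-5-(TBSO)-1,7-bis[4-(TIPSO)phenyl]heptan-1-one | O=C(C[C@@H](c1c(OCOC)cc(OC)cc1OCOC)C[C@H](O[Si](C)(C)C(C)(C)C)CCc1ccc(O[Si](C(C)C)(C(C)C)C(C)C)cc1)c1ccc(O[Si](C(C)C)(C(C)C)C(C)C)cc1 | intermediate
28 | (1S,3R,5R)-3-[4-methoxy-2,6-bis(methoxymethoxy)phenyl]-5-(TBSO)-1,7-bis[4-(TIPSO)phenyl]heptan-1-ol | O[C@H](c1ccc(O[Si](C(C)C)(C(C)C)C(C)C)cc1)C[C@@H](c1c(OCOC)cc(OC)cc1OCOC)C[C@H](O[Si](C)(C)C(C)(C)C)CCc1ccc(O[Si](C(C)C)(C(C)C)C(C)C)cc1 | intermediate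
29 | (1S,3S,5R)-3-[4-methoxy-2,6-bis(TMSO)phenyl]-5-(TBSO)-1-(TMSO)-1,7-bis[4-(TIPSO)phenyl]heptane | C[Si](C)(C)O[C@H](c1ccc(O[Si](C(C)C)(C(C)C)C(C)C)cc1)C[C@@H](c1c(O[Si](C)(C)C)cc(OC)cc1O[Si](C)(C)C)C[C@H](O[Si](C)(C)C(C)(C)C)CCc1ccc(O[Si](C(C)C)(C(C)C)C(C)C)cc1 | intermediate
30 | (1S,3R,5R)-3-(2,6-dihydroxy-4-methoxyphenyl)-5-(TBSO)-1,7-bis[4-(TIPSO)phenyl]heptan-1-ol | O[C@H](c1ccc(O[Si](C(C)C)(C(C)C)C(C)C)cc1)C[C@@H](c1c(O)cc(OC)cc1O)C[C@H](O[Si](C)(C)C(C)(C)C)CCc1ccc(O[Si](C(C)C)(C(C)C)C(C)C)cc1 | intermediate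
31 | (2R,4R)-4-[(2R)-2-(TBSO)-4-[4-(TIPSO)phenyl]butyl]-7-methoxy-2-[4-(TIPSO)phenyl]chroman-5-ol | COc1cc(O)c2c(c1)O[C@@H](c1ccc(O[Si](C(C)C)(C(C)C)C(C)C)cc1)C[C@@H]2C[C@H](O[Si](C)(C)C(C)(C)C)CCc1ccc(O[Si](C(C)C)(C(C)C)C(C)C)cc1 | intermediate
32 | (2R,4R)-5-(TBSO)-4-[(2R)-2-(TBSO)-4-[4-(TIPSO)phenyl]butyl]-7-methoxy-2-[4-(TIPSO)phenyl]chroman | COc1cc(O[Si](C)(C)C(C)(C)C)c2c(c1)O[C@@H](c1ccc(O[Si](C(C)C)(C(C)C)C(C)C)cc1)C[C@@H]2C[C@H](O[Si](C)(C)C(C)(C)C)CCc1ccc(O[Si](C(C)C)(C(C)C)C(C)C)cc1 | intermediate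
33 | (2R,4R)-8-bromo-5-(TBSO)-4-[(2R)-2-(TBSO)-4-[4-(TIPSO)phenyl]butyl]-7-methoxy-2-[4-(TIPSO)phenyl]chroman | COc1cc(O[Si](C)(C)C(C)(C)C)c2c(c1Br)O[C@@H](c1ccc(O[Si](C(C)C)(C(C)C)C(C)C)cc1)C[C@@H]2C[C@H](O[Si](C)(C)C(C)(C)C)CCc1ccc(O[Si](C(C)C)(C(C)C)C(C)C)cc1 | intermediate
34 | [(2R,4R)-5-(TBSO)-4-[(2R)-2-(TBSO)-4-[4-(TIPSO)phenyl]butyl]-7-methoxy-2-[4-(TIPSO)phenyl]chroman-8-yl]lithium | COc1cc(O[Si](C)(C)C(C)(C)C)c2c(c1[Li])O[C@@H](c1ccc(O[Si](C(C)C)(C(C)C)C(C)C)cc1)C[C@@H]2C[C@H](O[Si](C)(C)C(C)(C)C)CCc1ccc(O[Si](C(C)C)(C(C)C)C(C)C)cc1 | intermediate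
35 | lithium (2E)-1-[methoxy(methyl)amino]-1-[the chroman-8-yl group of 34]-3-[4-(TIPSO)phenyl]prop-2-en-1-olate (tetrahedral adduct, new centre unassigned) | COc1cc(O[Si](C)(C)C(C)(C)C)c2c(c1C(O[Li])(N(C)OC)/C=C/c1ccc(O[Si](C(C)C)(C(C)C)C(C)C)cc1)O[C@@H](c1ccc(O[Si](C(C)C)(C(C)C)C(C)C)cc1)C[C@@H]2C[C@H](O[Si](C)(C)C(C)(C)C)CCc1ccc(O[Si](C(C)C)(C(C)C)C(C)C)cc1 | intermediate
36 | (2E)-1-[(2R,4R)-5-(TBSO)-4-[(2R)-2-(TBSO)-4-[4-(TIPSO)phenyl]butyl]-7-methoxy-2-[4-(TIPSO)phenyl]chroman-8-yl]-3-[4-(TIPSO)phenyl]prop-2-en-1-one | COc1cc(O[Si](C)(C)C(C)(C)C)c2c(c1C(=O)/C=C/c1ccc(O[Si](C(C)C)(C(C)C)C(C)C)cc1)O[C@@H](c1ccc(O[Si](C(C)C)(C(C)C)C(C)C)cc1)C[C@@H]2C[C@H](O[Si](C)(C)C(C)(C)C)CCc1ccc(O[Si](C(C)C)(C(C)C)C(C)C)cc1 | intermediate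
37 | (2E)-1-[(2R,4S)-5-hydroxy-4-[(2R)-2-hydroxy-4-(4-hydroxyphenyl)butyl]-2-(4-hydroxyphenyl)-7-methoxychroman-8-yl]-3-(4-hydroxyphenyl)prop-2-en-1-one | COc1cc(O)c2c(c1C(=O)/C=C/c1ccc(O)cc1)O[C@@H](c1ccc(O)cc1)C[C@@H]2C[C@H](O)CCc1ccc(O)cc1 | target

**Totals**
Total step count: 20.
Longest linear sequence: 13 steps (4, 5, 6, 7, 11, 13, 14, 15, 16, 17, 18, 19, 20, from 4-iodophenol).

**Steps most likely to fail, with fallbacks**

Step 13 (the proposed arylation). The doubly ortho-substituted arylzinc may transfer to rhodium or insert too slowly, or the sense or level of induction may be poor; if the sense is opposite, the antipodal ligand is used. The fallback is known auxiliary chemistry, sets out from 14 (with 24 and 18) and returns at 27. (R)-4-Phenyl-1,3-oxazolidin-2-one is N-acylated (n-BuLi, acryloyl chloride, THF, −78 °C) to (4R)-3-acryloyl-4-phenyl-1,3-oxazolidin-2-one F1. Cross-metathesis of 14 with F1 under the conditions of step 11 gives (4R)-3-[(2E,5R)-5-(TBSO)-7-[4-(TIPSO)phenyl]hept-2-enoyl]-4-phenyl-1,3-oxazolidin-2-one F2. Aryllithium 24 is converted with MgBr2·OEt2 and CuBr·SMe2 (THF/Me2S, −20 °C) into the aryl copper reagent, which adds to the chelated s-cis enoyl imide from the face opposite the 4-phenyl group to give (4R)-3-[(3S,5R)-3-[4-methoxy-2,6-bis(methoxymethoxy)phenyl]-5-(TBSO)-7-[4-(TIPSO)phenyl]heptanoyl]-4-phenyl-1,3-oxazolidin-2-one F3. Me(MeO)NH·HCl/AlMe3 (CH2Cl2, 0 °C) turns F3 into (3S,5R)-N-methoxy-3-[4-methoxy-2,6-bis(methoxymethoxy)phenyl]-N-methyl-5-(TBSO)-7-[4-(TIPSO)phenyl]heptanamide F4, and the aryl Grignard reagent 18 (THF, 0 °C) converts F4 into ketone 27.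

Step 15 (MOM removal beside the benzylic alcohol). The p-silyloxybenzylic alcohol may ionise or cyclise prematurely under the silyl triflate, and 30 may not survive silica. The fallback changes the order so that the alcohol is made only after the MOM groups are gone; it sets out from 27 and returns at 30. TESOTf/2,2'-bipyridyl (CH2Cl2, 0 °C) converts both aryl MOM ethers of 27 directly into aryl triethylsilyl ethers, giving (3S,5R)-3-[4-methoxy-2,6-bis(triethylsilyloxy)phenyl]-5-(TBSO)-1,7-bis[4-(TIPSO)phenyl]heptan-1-one F5. CBS reduction with (R)-2-methyl-CBS-oxazaborolidine and BH3·SMe2 (THF, −20 °C) gives (1S,3R,5R)-3-[4-methoxy-2,6-bis(triethylsilyloxy)phenyl]-5-(TBSO)-1,7-bis[4-(TIPSO)phenyl]heptan-1-ol F6. K2CO3/MeOH at 0 °C removes only the two labile aryl TES groups of F6 and delivers triol 30.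

Step 16 (Mitsunobu closure). The electron-rich benzylic oxyphosphonium may ionise, which would erode the configuration at C2 or give the styrene. The fallback closes the ring under thermodynamic instead of SN2 control; it sets out from 30 and returns at 31. Camphorsulfonic acid (10 mol%) in CH2Cl2 (0 °C → rt) ionises the benzylic alcohol reversibly, and ring closure equilibrates through C2–O1 heterolysis toward the 2,4-trans chroman 31 (C4 chain pseudoaxial, away from the C5 oxygen; C2 aryl equatorial). The minor 2,4-cis epimer (2S,4R)-4-[(2R)-2-(TBSO)-4-[4-(TIPSO)phenyl]butyl]-7-methoxy-2-[4-(TIPSO)phenyl]chroman-5-ol F7 is separated by chromatography and put back into the acid.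

**Further compounds**
F1 | step 13 | (4R)-3-acryloyl-4-phenyl-1,3-oxazolidin-2-one | O=C1OC[C@@H](c2ccccc2)N1C(=O)C=C
F2 | step 13 | (4R)-3-[(2E,5R)-5-(TBSO)-7-[4-(TIPSO)phenyl]hept-2-enoyl]-4-phenyl-1,3-oxazolidin-2-one | O=C1OC[C@@H](c2ccccc2)N1C(=O)/C=C/C[C@H](O[Si](C)(C)C(C)(C)C)CCc1ccc(O[Si](C(C)C)(C(C)C)C(C)C)cc1
F3 | step 13 | (4R)-3-[(3S,5R)-3-[4-methoxy-2,6-bis(methoxymethoxy)phenyl]-5-(TBSO)-7-[4-(TIPSO)phenyl]heptanoyl]-4-phenyl-1,3-oxazolidin-2-one | O=C1OC[C@@H](c2ccccc2)N1C(=O)C[C@@H](c1c(OCOC)cc(OC)cc1OCOC)C[C@H](O[Si](C)(C)C(C)(C)C)CCc1ccc(O[Si](C(C)C)(C(C)C)C(C)C)cc1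
F4 | step 13 | (3S,5R)-N-methoxy-3-[4-methoxy-2,6-bis(methoxymethoxy)phenyl]-N-methyl-5-(TBSO)-7-[4-(TIPSO)phenyl]heptanamide | CON(C)C(=O)C[C@@H](c1c(OCOC)cc(OC)cc1OCOC)C[C@H](O[Si](C)(C)C(C)(C)C)CCc1ccc(O[Si](C(C)C)(C(C)C)C(C)C)cc1
F5 | step 15 | (3S,5R)-3-[4-methoxy-2,6-bis(triethylsilyloxy)phenyl]-5-(TBSO)-1,7-bis[4-(TIPSO)phenyl]heptan-1-one | O=C(C[C@@H](c1c(O[Si](CC)(CC)CC)cc(OC)cc1O[Si](CC)(CC)CC)C[C@H](O[Si](C)(C)C(C)(C)C)CCc1ccc(O[Si](C(C)C)(C(C)C)C(C)C)cc1)c1ccc(O[Si](C(C)C)(C(C)C)C(C)C)cc1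
F6 | step 15 | (1S,3R,5R)-3-[4-methoxy-2,6-bis(triethylsilyloxy)phenyl]-5-(TBSO)-1,7-bis[4-(TIPSO)phenyl]heptan-1-ol | O[C@H](c1ccc(O[Si](C(C)C)(C(C)C)C(C)C)cc1)C[C@@H](c1c(O[Si](CC)(CC)CC)cc(OC)cc1O[Si](CC)(CC)CC)C[C@H](O[Si](C)(C)C(C)(C)C)CCc1ccc(O[Si](C(C)C)(C(C)C)C(C)C)cc1
F7 | step 16 | (2S,4R)-4-[(2R)-2-(TBSO)-4-[4-(TIPSO)phenyl]butyl]-7-methoxy-2-[4-(TIPSO)phenyl]chroman-5-ol | COc1cc(O)c2c(c1)O[C@H](c1ccc(O[Si](C(C)C)(C(C)C)C(C)C)cc1)C[C@@H]2C[C@H](O[Si](C)(C)C(C)(C)C)CCc1ccc(O[Si](C(C)C)(C(C)C)C(C)C)cc1
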